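The α-methylene-γ-butyrolactone (O, C16, C15=C17) touches the 14-membered carbocycle only at C1 and C2, and C2 is allylic to C3=C4. The whole lactone is therefore added last: a palladium-catalysed heteroannulation of 2-bromoacrylic acid onto the (1E,3E)-diene of a lactone-free cembratriene forms the C15–C1 and O–C2 bonds, the lactone ring and both ring-fusion stereocentres in one operation and leaves C3=C4 behind. The carbocycle, already carrying the C8, C11, C12 and C13 stereocentres, is built from (R)-linalool by enal propargylation, matched Sharpless epoxidation, Suzuki diene coupling and ring-closing metathesis at C6=C7.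

Key step: step 10

Remark on numbering: cembrane numbering is used throughout (C1 ring-fusion CH, C2 CH–O, C3=C4(Me), C5, C6=C7, C8(Me)(OH), C9, C10, C11–C12(Me) epoxide, C13 OAc, C14; lactone C15 alpha carbon, C16 carbonyl, C17 methylene).
Remark on the starting material: commercial (R)-(−)-linalool is assumed to be of high enantiomeric purity; its carbinol centre becomes C8 and is never touched.

Step 1
Reactants: 1 (R)-(−)-linalool
Product: 2 (2E,6R)-2,6-dimethylocta-2,7-diene-1,6-diol
Conditions: SeO2 (0.3 equiv), t-BuOOH (70% in water, 3 equiv), salicylic acid (0.1 equiv), CH2Cl2, rt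
Reagents that add atoms: tert-butyl hydroperoxide, CC(C)(C)OO (oxygen passed on through catalytic selenium dioxide, O=[Se]=O)
Why: Catalytic SeO2 allylic oxidation (ene reaction, then [2,3]-sigmatropic shift) should attack the (E)-methyl group of the trisubstituted alkene, because the vinyl group has no allylic hydrogen and the tertiary carbinol centre is not involved.

Step 2
Reactants: 2 (2E,6R)-2,6-dimethylocta-2,7-diene-1,6-diol
Product: 3 (2E,6R)-6-hydroxy-2,6-dimethylocta-2,7-dienal
Conditions: activated MnO2 (15 equiv), CH2Cl2, rt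
Reagents that add atoms: none
Why: MnO2 oxidation is selective for the primary allylic alcohol, the tertiary alcohol cannot be oxidised and the E geometry of the enal should be kept.

Step 3
Reactants: 3 (2E,6R)-6-hydroxy-2,6-dimethylocta-2,7-dienal; 4 allenylboronic acid pinacol ester
Product: 6 (3R,6E,8S)-3,7-dimethylundeca-1,6-dien-10-yne-3,8-diol, via pinacol borate ester 5 (not isolated)
Conditions: 4 (1.5 equiv), (S)-TRIP phosphoric acid [(S)-3,3′-bis(2,4,6-triisopropylphenyl)-1,1′-binaphthyl-2,2′-diyl hydrogen phosphate] (5 mol%), 4 Å molecular sieves, toluene, −20 °C; then aq. NaHCO3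
Reagents that add atoms: none
Why: Chiral phosphoric acid-catalysed propargylation (SE2′ transfer from the allenylboronate through a closed six-membered transition state) should add to the Si face of the formyl group and set C13 as S under catalyst control, the (S)-catalyst being the mirror image of the catalyst hand that gives (R)-carbinols from aryl and α,β-unsaturated aldehydes.

Step 4
Reactants: 6 (3R,6E,8S)-3,7-dimethylundeca-1,6-dien-10-yne-3,8-diol
Product: 7 (1S)-1-[(2S,3S)-3-[(3R)-3-hydroxy-3-methylpent-4-en-1-yl]-2-methyloxiran-2-yl]but-3-yn-1-ol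
Conditions: Ti(Oi-Pr)4 (10 mol%), L-(+)-diisopropyl tartrate (13 mol%), t-BuOOH (in decane, 1.5 equiv), 4 Å molecular sieves, CH2Cl2, −20 °C
Reagents that add atoms: tert-butyl hydroperoxide, CC(C)(C)OO
Why: Sharpless asymmetric epoxidation in its matched sense: L-(+)-tartrate reacts fastest with (S)-configured secondary (E)-allylic alcohols and delivers oxygen syn to the hydroxyl on the face that gives the erythro 11S,12S epoxide, a preference reinforced by A(1,2) strain from the C12 methyl group, while the tertiary allylic alcohol, its vinyl group and the alkyne should not react at −20 °C.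

Step 5
Reactants: 7 (1S)-1-[(2S,3S)-3-[(3R)-3-hydroxy-3-methylpent-4-en-1-yl]-2-methyloxiran-2-yl]but-3-yn-1-ol
Product: 8 (1S)-1-[(2R,3S)-3-[(3R)-3-hydroxy-3-methylpent-4-en-1-yl]-2-methyloxiran-2-yl]but-3-yn-1-yl acetate
Conditions: Ac2O (1.5 equiv), pyridine (3 equiv), DMAP (5 mol%), CH2Cl2, 0 °C
Reagents that add atoms: acetic anhydride, CC(=O)OC(C)=O
Why: DMAP-catalysed acylation should take the secondary C13 hydroxyl and leave the hindered tertiary C8 hydroxyl, with no stereocentre touched (the oxirane descriptor changes only through the priority rules).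

Step 6
Reactants: 8 (1S)-1-[(2R,3S)-3-[(3R)-3-hydroxy-3-methylpent-4-en-1-yl]-2-methyloxiran-2-yl]but-3-yn-1-yl acetate
Product: 9 (1S,3E)-1-[(2R,3S)-3-[(3R)-3-hydroxy-3-methylpent-4-en-1-yl]-2-methyloxiran-2-yl]-4-(4,4,5,5-tetramethyl-1,3,2-dioxaborolan-2-yl)but-3-en-1-yl acetate
Conditions: B2pin2 (1.1 equiv), CuCl (5 mol%), Xantphos (6 mol%), NaOt-Bu (10 mol%), MeOH (2 equiv), THF, rt
Reagents that add atoms: bis(pinacolato)diboron, CC1(C)OB(OC1(C)C)B1OC(C)(C)C(C)(C)O1
Why: Copper-catalysed formal hydroboration (syn borylcupration of the terminal alkyne with boron on the terminal carbon, then protonation by methanol) should give the (E)-alkenylboronate, since the boryl-copper species does not add to the unactivated vinyl group and the homopropargylic acetate cannot undergo β-elimination.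

Step 7
Reactants: 10 pent-1-en-4-yne
Product: 12 (1E)-1-iodo-2-methylpenta-1,4-diene, via alkenylalane 11 (not isolated)
Conditions: Me3Al (2.5 equiv), Cp2ZrCl2 (0.25 equiv), CH2Cl2, 0 °C to rt; then I2 (1.2 equiv), THF, −30 to 0 °C
Reagents that add atoms: trimethylaluminium, C[Al](C)C; iodine, II
Why: Negishi zirconium-catalysed carboalumination adds methyl and aluminium syn across the alkyne with aluminium on the terminal carbon, and iodinolysis with retention should give the (E)-iodide, the terminal alkene being much less reactive.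

Step 8
Reactants: 9 (E)-alkenylboronate; 12 (1E)-1-iodo-2-methylpenta-1,4-diene
Product: 13 (1S,3E,5E)-1-[(2R,3S)-3-[(3R)-3-hydroxy-3-methylpent-4-en-1-yl]-2-methyloxiran-2-yl]-6-methylnona-3,5,8-trien-1-yl acetate
Conditions: 12 (1.3 equiv), Pd(dppf)Cl2 (5 mol%), K3PO4 (3 equiv), THF/H2O (5:1), rt
Reagents that add atoms: none
Why: Suzuki–Miyaura coupling of an alkenylboronate with an alkenyl iodide proceeds with retention at both partners and should give the (E,E)-diene C1=C2–C3=C4, the mild phosphate base sparing acetate and epoxide.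

Step 9
Reactants: 13 open-chain tetraene acetate
Product: 14 (1R,2S,4E,6E,9E,11R,14S)-11-hydroxy-1,7,11-trimethyl-15-oxabicyclo[12.1.0]pentadeca-4,6,9-trien-2-yl acetate (the lactone-free carbocycle: 13-acetoxy-11,12-epoxy-8-hydroxy ring with 1E,3E,6E alkenes)
Conditions: second-generation Grubbs catalyst RuCl2(=CHPh)(PCy3)(H2IMes) (10 mol%, in portions), 1,4-benzoquinone (20 mol%), CH2Cl2 (1 mM), 40 °C
Reagents that add atoms: none
Why: Ring-closing metathesis between the allyl terminus and the vinyl group of the tertiary carbinol should close the 14-membered ring at C6=C7 with E geometry (quaternary C8 neighbour, thermodynamic control), the internal diene being far less reactive and the E geometry of C3=C4 keeping the C6 carbene away from C1=C2.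

Step 10
Reactants: 14 lactone-free carbocyclic triene; 15 2-bromoacrylic acid
Product: 16 (1S,2S,3E,6E,8R,11S,12R,13S)-13-acetoxy-11,12-epoxy-8-hydroxycembra-3,6,15(17)-trien-16,2-olide (target)
Conditions: Pd(OAc)2 (10 mol%), PPh3 (20 mol%), n-Bu4NCl (1.5 equiv), NaHCO3 (3 equiv), DMF, 60 °C, 15 (2 equiv) added slowly
Reagents that add atoms: none
Why: Zerovalent palladium (formed in situ from Pd(OAc)2) inserts into the C–Br bond of the 2-bromoacrylate, the 1-carboxyvinyl–palladium bromide adds syn across C1=C2 with carbon going to C1 to give a syn-η3-allyl complex over C2–C3–C4, and the tethered carboxylate attacks C2 from the face opposite palladium, releasing zerovalent palladium. The closest known reaction type is the Larock heteroannulation of 1,3-dienes with halide-bearing aryl or vinylic carboxylic acids (carbopalladation, then capture of the π-allyl by the carboxylate). The lactone, the only ring closed, forms by 5-exo attack of oxygen on the allyl terminus C2, the seven-membered alternative at the fully substituted C4 being disfavoured. C1 is set by the face of carbopalladation: in the conformer that keeps the C13 acetoxy group anti to C1 about C13–C14 the ring chain covers the Si face of C1, so palladium should add from the open Re face to give 1S, and C2 then follows stereospecifically, because syn carbopalladation and anti C–O formation across an E alkene give the cis-fused lactone (2S) while the syn-allyl geometry keeps C3=C4 E. The step needs the diene to react before C6=C7 (a conjugated diene inserts faster and C6=C7 is flanked by quaternary C8), C1 before C4 (C4 is fully substituted), and outer-sphere C–O formation, for which chloride occupies the site that an inner-sphere carboxylate transfer, leading to the trans lactone, would need.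

Compound list
1 | (R)-(−)-linalool, (3R)-3,7-dimethylocta-1,6-dien-3-ol | C=C[C@](C)(O)CCC=C(C)C | starting material
2 | (2E,6R)-2,6-dimethylocta-2,7-diene-1,6-diol | C=C[C@](C)(O)CC/C=C(\C)CO | intermediate
3 | (2E,6R)-6-hydroxy-2,6-dimethylocta-2,7-dienal | C=C[C@](C)(O)CC/C=C(\C)C=O | intermediate
4 | allenylboronic acid pinacol ester, 4,4,5,5-tetramethyl-2-(propa-1,2-dien-1-yl)-1,3,2-dioxaborolane | C=C=CB1OC(C)(C)C(C)(C)O1 | starting material
5 | pinacol borate ester of 6 at the C13 oxygen | C=C[C@](C)(O)CC/C=C(\C)[C@@H](OB1OC(C)(C)C(C)(C)O1)CC#C | intermediate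
6 | (3R,6E,8S)-3,7-dimethylundeca-1,6-dien-10-yne-3,8-diol | C=C[C@](C)(O)CC/C=C(\C)[C@@H](O)CC#C | intermediate
7 | (1S)-1-[(2S,3S)-3-[(3R)-3-hydroxy-3-methylpent-4-en-1-yl]-2-methyloxiran-2-yl]but-3-yn-1-ol | C=C[C@](C)(O)CC[C@@H]1O[C@@]1(C)[C@@H](O)CC#C | intermediate
8 | (1S)-1-[(2R,3S)-3-[(3R)-3-hydroxy-3-methylpent-4-en-1-yl]-2-methyloxiran-2-yl]but-3-yn-1-yl acetate | C=C[C@](C)(O)CC[C@@H]1O[C@@]1(C)[C@@H](OC(C)=O)CC#C | intermediate
9 | (1S,3E)-1-[(2R,3S)-3-[(3R)-3-hydroxy-3-methylpent-4-en-1-yl]-2-methyloxiran-2-yl]-4-(4,4,5,5-tetramethyl-1,3,2-dioxaborolan-2-yl)but-3-en-1-yl acetate | C=C[C@](C)(O)CC[C@@H]1O[C@@]1(C)[C@@H](OC(C)=O)C/C=C/B2OC(C)(C)C(C)(C)O2 | intermediate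
10 | pent-1-en-4-yne | C=CCC#C | starting material
11 | dimethyl[(1E)-2-methylpenta-1,4-dien-1-yl]alumane | C[Al](C)/C=C(\C)CC=C | intermediate
12 | (1E)-1-iodo-2-methylpenta-1,4-diene | I/C=C(\C)CC=C | intermediate
13 | (1S,3E,5E)-1-[(2R,3S)-3-[(3R)-3-hydroxy-3-methylpent-4-en-1-yl]-2-methyloxiran-2-yl]-6-methylnona-3,5,8-trien-1-yl acetate | C=C[C@](C)(O)CC[C@@H]1O[C@@]1(C)[C@@H](OC(C)=O)C/C=C/C=C(\C)CC=C | intermediate
14 | (1R,2S,4E,6E,9E,11R,14S)-11-hydroxy-1,7,11-trimethyl-15-oxabicyclo[12.1.0]pentadeca-4,6,9-trien-2-yl acetate | C1/C=C/C=C(\C)C/C=C/[C@](C)(O)CC[C@@H]2O[C@@]2(C)[C@H]1OC(C)=O | intermediate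
15 | 2-bromoacrylic acid, 2-bromoprop-2-enoic acid | C=C(Br)C(=O)O | starting material
16 | (1S,2S,3E,6E,8R,11S,12R,13S)-13-acetoxy-11,12-epoxy-8-hydroxycembra-3,6,15(17)-trien-16,2-olide | C=C1C(=O)O[C@H]2/C=C(\C)C/C=C/[C@](C)(O)CC[C@@H]3O[C@@]3(C)[C@@H](OC(C)=O)C[C@@H]12 | target

Total step count: 10. Longest linear sequence: 9 steps (steps 1 to 6, then 8 to 10); step 7 is a one-step side branch.

Steps most likely to fail

1. Step 10. The carbopalladation may take the wrong face of the macrocyclic diene, which would give the 1R,2R cis lactone. The C–O bond may also form by inner-sphere transfer (trans lactone), or zerovalent palladium may re-ionise the allylic lactone and erode the kinetic outcome. The conformational argument for Re-face attack is a model, not a certainty. The fallback sets out from tetraene 13 and acid 15 and comes back at 16. The heteroannulation is run on the open-chain (E,E)-diene of 13 with Pd2(dba)3 and a BINOL-derived phosphoramidite ligand, so that the ligand and not the ring conformation chooses the Re face of C1; this should give the open-chain α-methylene lactone F1. Ring-closing metathesis of F1 between its allyl terminus and the vinyl carbinol (second-generation Grubbs catalyst, high dilution) then closes the 14-membered ring directly to 16.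

2. Step 9. The metathesis may give oligomers, the Z alkene, or migration of the skipped C3=C4/C6 diene into conjugation. The fallback sets out from boronate 9 and iodide 12 and comes back at 14. Cross-metathesis of the vinyl carbinol of 9 with the allyl terminus of 12 (excess 12, second-generation Hoveyda–Grubbs catalyst RuCl2(=CH-C6H4-2-Oi-Pr)(H2IMes)) should give the E-configured seco iodide–boronate F2. Intramolecular Suzuki–Miyaura coupling of F2 (Pd(dppf)Cl2, K3PO4, THF/water, high dilution) then closes the ring at the C2–C3 diene bond to give 14.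

3. Step 4. The titanium Lewis acid may promote opening of the new epoxide by the C8 hydroxyl (tetrahydrofuran formation), or conversion may stall. The fallback sets out from diol 6 and comes back at 8. Selective acetylation of the secondary hydroxyl (Ac2O, pyridine, DMAP) gives the enyne acetate F3. Reagent-controlled Shi epoxidation of its trisubstituted alkene with the L-fructose-derived (enantiomeric) Shi ketone and KHSO5 in carbonate buffer at pH 10.5 (MeCN/dimethoxymethane/water, 0 °C), with no Lewis acid present, should then give 8.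

Further compounds
F1 | step 10 | (1S)-1-[(2R,3S)-3-[(3R)-3-hydroxy-3-methylpent-4-en-1-yl]-2-methyloxiran-2-yl]-2-[(2S,3S)-4-methylidene-2-[(1E)-2-methylpenta-1,4-dien-1-yl]-5-oxooxolan-3-yl]ethyl acetate | C=C[C@](C)(O)CC[C@@H]1O[C@@]1(C)[C@@H](OC(C)=O)C[C@H]2C(=C)C(=O)O[C@H]2/C=C(\C)CC=C
F2 | step 9 | (1S,3E)-1-[(2R,3S)-3-[(3R,4E,7E)-3-hydroxy-8-iodo-3,7-dimethylocta-4,7-dien-1-yl]-2-methyloxiran-2-yl]-4-(4,4,5,5-tetramethyl-1,3,2-dioxaborolan-2-yl)but-3-en-1-yl acetate | I/C=C(\C)C/C=C/[C@](C)(O)CC[C@@H]1O[C@@]1(C)[C@@H](OC(C)=O)C/C=C/B2OC(C)(C)C(C)(C)O2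
F3 | step 4 | (4S,5E,9R)-9-hydroxy-5,9-dimethylundeca-5,10-dien-1-yn-4-yl acetate | C=C[C@](C)(O)CC/C=C(\C)[C@@H](OC(C)=O)CC#C
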